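The pitfall is to set Tuesday's run beside Thursday's on the same day and read the gap as a weak order in substrate. I start instead from the balance of the gas in solution. Each tris adduct takes up 3 gas, so Tuesday's charge of 0.21 M asks for 27.4 times the 23 mM that the solution holds at saturation, and gas has to keep crossing over (mass transfer). It crosses at a rate proportional to csat − c(gas). If I assume every step is first order in dissolved gas, it is used at a rate proportional to c(gas) times the charge. Setting the two equal, on that assumption the time to reach any stage grows as 1 + c(substrate)/c_d, so a loaded flask runs the same course on a slower clock.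

common to all: gas 23 mM (held)
- Thursday's: substrate 0.0095 M; run made earlier
- Tuesday's: substrate 0.21 M; run made earlier
- amber: substrate 0.0080 M; time 25 d
- violet: substrate 0.020 M; time 25 d
- red: substrate 0.040 M; time 25 d
- blue: substrate 0.080 M; time 25 d
- grey: substrate 0.15 M; time 25 d

| run | time / d | tris adduct / % |
|---|---|---|
| Thursday's | 1.25 | 2 |
| Thursday's | 4.00 | 4 |
| Thursday's | 8.00 | 16 |
| Thursday's | 10.0 | 25 |
| Thursday's | 15.0 | 45 |
| Thursday's | 20.0 | 57 |
| Thursday's | 25.0 | 65 |
| Tuesday's | 2.08 | 0 |
| Tuesday's | 3.00 | 2 |
| Tuesday's | 5.00 | 0 |
| Tuesday's | 8.00 | 1 |
| Tuesday's | 10.0 | 10 |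
| Tuesday's | 15.0 | 23 |
| Tuesday's | 25.0 | 49 |

(scatter of a reading: 2 percentage points)

- at the start none of the gas is in solution
- "hardly changes" means that all values lie within two and a half points (for a concentration: within two and a half percent of the largest)

- [tris adduct] at the end for amber, violet, red, blue, grey, in this order
- the course of these numbers from the first flask to the last (falls all the way / hardly changes / rises, then falls / rises all the way / falls, then rises)

I can read the clock in two ways from separate readings. Interpolated between its readings, Thursday's flask reached Tuesday's final 49% after 16.7 d, where Tuesday's needed 25.0 d, a ratio of 0.667. It reached Tuesday's 23% after 9.56 d against 15.0 d, a ratio of 0.637. The two ratios part by 0.0296, and with readings that scatter by 2 percentage points I cannot tell whether that gap is noise or a clock that drifts with stage, so the mean, 0.652, is a working value and the single clock stays an assumption. From it I get 0.366 M for c_d, the doubling charge: the charge of substrate that, on the single clock, doubles the time to a stage.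

By my reckoning, grey at 25 d then stands where Thursday's flask stood at 18.2 d, which is 52.7%, or 0.0790 M. Amber maps onto 25.1 d, so it takes Thursday's last 65%, or 0.00520 M. The percentage falls while the charge grows 18.8 times, so I expect a row that rises all the way.

The forecast says 0.0053 M, 0.0124 M, 0.024 M, 0.045 M and 0.078 M, and rises all the way. It interpolates percentages against the logarithm of the charge, and of the concentrated run's delay it says “perhaps because gas supply or uptake is strained”.

The flasks give 0.00498 M, 0.0123 M, 0.0243 M, 0.0468 M and 0.0806 M: rises all the way.

    substrate + reagent → first product (k = 0.0108 M⁻¹ min⁻¹)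
    reagent + first product → bis adduct (k = 0.00373 M⁻¹ min⁻¹)
    reagent + bis adduct → tris adduct (k = 0.00550 M⁻¹ min⁻¹)
    gas ⇌ reagent, rate k4*(csat - [reagent]) (kL = 0.00197 min⁻¹)
    tris adduct ⇌ isomer of the product (K = 0.795, k = 2.22 × 10⁻⁵ min⁻¹)

In amber, gas crosses to reagent with a half-time of 0.244 d, far shorter than the 5.6 d half-life of reagent by the step to first product as charged, and reagent stands at 0.0227 M after 12.5 d, whereas grey's stands lower, at 0.0179 M. Carried to blue, the doubling charge 0.366 M maps its 25 d onto Thursday's 21.0 d, which gives 58.7%, and blue holds 58.5% tris adduct after 25.0 d.

The earlier runs and the new flask come from a simulation from invented constants.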